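**Retrosynthetic overview**

1. Numbering: ring A = C1–C4, C5, C10; ring B = C5–C10; β is the face of the C5 methyl. The target is cut at the C3–O ester (diyne acid 29, both (Z)-alkenes by late semihydrogenation) and at the 8,9-diol (acetonide).
2. The equatorial 3α and 9α oxygens are set under thermodynamic control, the axial 8α-OH by a bulky hydride, and C7 by Suzuki coupling of an α-iodo-6-en-8-one followed by conjugate reduction; the 6-en-8-one comes from transposition of the C6 vinylogous ester.
3. Feature on which the plan rests: ring B with oxygen on C8 and C9 and a methyl-bearing quaternary fusion carbon C5 is a masked 2-methoxy-5-methylbenzoquinone, and ring A with oxygen on C3 and methyl on C4 is a 3-silyloxypenta-1,3-diene.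
4. Ring order: ring B enters as the quinone; ring A is closed on it by one Diels–Alder reaction that forms C4–C5 and C1–C10 and fixes C5; C4 and C10 are then equilibrated to the trans-decalin.
5. Side chain: (S)-pent-1-yn-3-ol and hex-2-ynoic acid.

Key step: step 3

Assumption: the enantiomer of the binaphtholate titanium complex is taken to be the one leaving open the quinone face that gives the C5 configuration drawn in 5; the sense of induction is to be established on the first run.
Assumption: (S)-pent-1-yn-3-ol is taken as a purchasable building block.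

**Route**

Step 1
Reactants: 1 2-methoxy-5-methylphenol
Product: 2 2-methoxy-5-methyl-1,4-benzoquinone
Conditions: (KSO3)2NO, KH2PO4, H2O/acetone, rt
Reagents that add atoms: potassium nitrosodisulfonate, [K+].[K+].[O-]S(=O)(=O)N([O])S(=O)(=O)[O-]
Why: Teuber oxidation, in which the nitroxyl radical oxidises a phenol with a free para position to the para-quinone, the new carbonyl entering para to the hydroxyl.

Step 2
Reactants: 3 ethyl vinyl ketone
Product: 4 (Z)-3-(trimethylsilyloxy)penta-1,3-diene
Conditions: TMSOTf, Et3N, Et2O, 0 °C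
Reagents that add atoms: trimethylsilyl triflate, C[Si](C)(C)OS(=O)(=O)C(F)(F)F
Why: Soft enolisation (amine/silyl triflate) at the only enolisable side of the ketone should give mainly the (Z)-silyl dienol ether with oxygen and methyl syn, and any (E)-isomer cannot reach the s-cis conformation and stays inert in step 3.

Step 3
Reactants: 2 2-methoxy-5-methyl-1,4-benzoquinone, 4 (Z)-3-(trimethylsilyloxy)penta-1,3-diene
Product: 5 endo, cis-fused adduct (8-methoxy-4α,5β-dimethyl-10β-H, ring A 2-ene silyl enol ether, ring B 7-ene-6,9-dione)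
Conditions: BINOL/TiCl2(OiPr)2 (1:1, 30 mol %; the ligand antipode that furnishes 5), 4 Å MS, CH2Cl2, −40 → −20 °C
Reagents that add atoms: none
Why: Lewis acid-catalysed, concerted but asynchronous normal-demand [4+2] cycloaddition; the closest known reaction types are binaphtholate–titanium-catalysed Diels–Alder reactions of quinones with silyloxydienes and chelation-controlled cycloadditions at the methyl-substituted double bond of this same quinone. Titanium held between the C9 carbonyl and the C8 methoxy oxygen activates the C5=C10 bond and makes C5 its electrophilic β-carbon, so the C4 terminus of the diene, made nucleophilic by the C3 silyloxy group, bonds to C5 in advance of C1–C10 bonding. Ring A (C1–C4, C5, C10) is closed in an intermolecular suprafacial [4+2] mode by these two bonds, while the C7=C8 bond, deactivated as a vinylogous ester, stays out. Quaternary C5 is set by the quinone face left open by the binaphtholate ligand, C10 is tied to it by suprafacial addition (cis fusion), and C4 follows from the endo transition state and the outside methyl of the (Z)-diene. The step needs regioselectivity (C4 to C5, not to C10) and face selectivity at C5: the first is secured by the chelating methoxy-carbonyl pair of the quinone together with the donor oxygen on C3 of the diene, the second by the ligand. Because C4 and C10 are re-set by enolisation in step 4, only the configuration of C5 has to be carried out of this step.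

Step 4
Reactants: 5 endo, cis-fused adduct
Product: 7 trans-fused 8-methoxy-4β,5β-dimethyl-10α-H-decal-7-ene-3,6,9-trione, via cis-fused trione 6 (not isolated)
Conditions: NaOMe (0.3 equiv), MeOH, 0 °C → rt; AcOH
Reagents that add atoms: none
Why: Methoxide-induced desilylation of the silyl enol ether (protonation at C2, C4 untouched) is followed by reversible enolisation at C10 (through the C9 ketone) and C4 (through the C3 ketone), so that both settle in the trans-decalin with the equatorial 4β-methyl, while quaternary C5 prevents aromatisation of ring B.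

Step 5
Reactants: 7 trans-fused trione
Product: 8 3β,9β-dihydroxy-8-methoxy-4β,5β-dimethyl-10α-H-decal-7-en-6-one
Conditions: NaBH4, CeCl3·7H2O, MeOH/CH2Cl2, −78 → 0 °C
Reagents that add atoms: none
Why: Luche 1,2-reduction, in which hydride should reach C3 and C9 from the α face because the axial C5 methyl is syn-axial to the β trajectory at both, giving the two axial β-alcohols and leaving the unreactive vinylogous ester carbonyl C6; a wrong C9 epimer is of no concern because C9 is re-set in step 8.

Step 6
Reactants: 8 3β,9β-diol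
Product: 9 3β,9β-bis(tert-butyldimethylsilyloxy)-8-methoxy-decal-7-en-6-one
Conditions: TBSOTf, 2,6-lutidine, CH2Cl2, 0 °C → rt
Reagents that add atoms: tert-butyldimethylsilyl triflate, CC(C)(C)[Si](C)(C)OS(=O)(=O)C(F)(F)F
Why: Silylation with a silyl triflate is strong enough for the two hindered axial alcohols, and the C9 silyl ether later keeps the α-ketol from tautomerising to a diosphenol.

Step 7
Reactants: 9 bis-silyl ether vinylogous ester
Product: 11 3β,9β-bis(silyloxy)-4β,5β-dimethyl-10α-H-decal-6-en-8-one, via allylic alcohol 10 (not isolated)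
Conditions: i-Bu2AlH, CH2Cl2, −78 °C; then 1 M HCl, THF, 0 °C
Reagents that add atoms: water, O
Why: Stork–Danheiser transposition, in which 1,2-reduction of the vinylogous ester carbonyl C6 and acid hydrolysis of the β-hydroxy enol ether with loss of the C6 hydroxyl move the carbonyl to C8 and the alkene to C6=C7, the silyl ethers surviving brief cold dilute acid.

Step 8
Reactants: 11 9β-silyloxy enone
Product: 12 3β,9α-bis(silyloxy)-4β,5β-dimethyl-10α-H-decal-6-en-8-one
Conditions: DBU, toluene, 60 °C
Reagents that add atoms: none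
Why: Base-mediated epimerisation through the C8/C9 enolate, C9-H being the only enolisable hydrogen, should move the silyloxy group from the position syn-axial to the C5 methyl to the equatorial 9α position.

Step 9
Reactants: 12 9α-silyloxy enone
Product: 13 7-iodo-6-en-8-one
Conditions: I2, pyridine, CH2Cl2, 0 °C → rt
Reagents that add atoms: iodine, II
Why: α-Iodination of an enone by conjugate addition of pyridine, iodination of the enolate and elimination (Baylis–Hillman-type sequence) places iodine on C7.

Step 10
Reactants: 13 7-iodo-6-en-8-one, 14 isopropenylboronic acid pinacol ester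
Product: 15 7-isopropenyl-6-en-8-one (cross-conjugated dienone)
Conditions: PdCl2(dppf) (5 mol %), K3PO4, dioxane/H2O, 60 °C
Reagents that add atoms: none
Why: Suzuki–Miyaura coupling of an α-iodoenone with an alkenylboronate forms the C7–isopropenyl bond, and the product is used at once to avoid dimerisation of the 2-acyl diene.

Step 11
Reactants: 15 7-isopropenyl-6-en-8-one
Product: 16 7α-isopropenyl-3β,9α-bis(silyloxy)-4β,5β-dimethyl-10α-H-decal-8-one
Conditions: [(Ph3P)CuH]6, H2O (degassed), THF/toluene, rt
Reagents that add atoms: none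
Why: Copper hydride conjugate reduction delivers hydride to C6, and kinetic protonation of the resulting dienolate at its α-carbon C7 (not at the terminal CH2) keeps the isopropenyl group out of conjugation, axial protonation placing it equatorial (α) and away from the C5 methyl, which is also the more stable epimer.

Step 12
Reactants: 16 7α-isopropenyl 8-ketone
Product: 17 8α-hydroxy-7α-isopropenyl-3β,9α-bis(silyloxy)-decalin
Conditions: LiBH(s-Bu)3, THF, −78 °C; aq. NH4Cl
Reagents that add atoms: none
Why: The bulky trialkylborohydride attacks the C8 ketone along the equatorial direction and should give the axial 8α-alcohol, cis to both equatorial neighbours, without enolising the sensitive α-isopropenyl ketone.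

Step 13
Reactants: 17 8α-alcohol bis-silyl ether
Product: 18 7α-isopropenyl-4β,5β-dimethyl-10α-H-decalin-3β,8α,9α-triol
Conditions: TBAF, THF, rt → 50 °C
Reagents that add atoms: none
Why: Fluoride desilylation removes both silyl ethers, including the hindered axial one at C3.

Step 14
Reactants: 18 3β,8α,9α-triol
Product: 19 8α,9α-O-isopropylidene-3β-ol
Conditions: 2,2-dimethoxypropane, PPTS, acetone, rt
Reagents that add atoms: 2,2-dimethoxypropane, COC(C)(C)OC
Why: Acetalisation can close a five-membered acetonide only across the cis 8α,9α-diol, which leaves the C3 hydroxyl as the single free alcohol.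

Step 15
Reactants: 19 acetonide 3β-ol
Product: 20 8α,9α-O-isopropylidene-3-ketone
Conditions: Dess–Martin periodinane, NaHCO3, CH2Cl2, rt
Reagents that add atoms: none
Why: Dess–Martin oxidation under buffered conditions returns the C3 ketone without touching the acetonide or the alkene, and the adjacent equatorial 4β-methyl is already the stable epimer.

Step 16
Reactants: 20 acetonide 3-ketone
Product: 21 8α,9α-O-isopropylidene-3α-ol
Conditions: Li, NH3(l), THF, EtOH, −78 °C; NH4Cl
Reagents that add atoms: none
Why: Dissolving-metal ketone reduction is under thermodynamic control and should give the equatorial 3α-alcohol, trans to the 4β-methyl, where hydride reagents give the axial epimer, the isolated alkene and the acetonide being inert.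

Step 17
Reactants: 22 (S)-pent-1-yn-3-ol
Product: 23 (S)-3-(tert-butyldimethylsilyloxy)pent-1-yne
Conditions: TBSCl, imidazole, DMF, rt
Reagents that add atoms: tert-butyldimethylsilyl chloride, CC(C)(C)[Si](C)(C)Cl
Why: Standard silylation protects the propargylic alcohol for the acetylide chemistry.

Step 18
Reactants: 23 (S)-3-(tert-butyldimethylsilyloxy)pent-1-yne
Product: 25 tert-butyl (S)-4-(tert-butyldimethylsilyloxy)hex-2-ynoate, via lithium acetylide 24 (not isolated)
Conditions: n-BuLi, THF, −78 °C; Boc2O, −78 → 0 °C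
Reagents that add atoms: di-tert-butyl dicarbonate, CC(C)(C)OC(=O)OC(=O)OC(C)(C)C
Why: C-Acylation of the lithium acetylide with the dicarbonate gives the tert-butyl ynoate without touching the stereocentre.

Step 19
Reactants: 25 tert-butyl (S)-4-(silyloxy)hex-2-ynoate
Product: 26 tert-butyl (S)-4-hydroxyhex-2-ynoate
Conditions: TBAF, AcOH, THF, 0 °C
Reagents that add atoms: none
Why: Acetic acid-buffered fluoride desilylation frees the alcohol without base-induced isomerisation of the γ-hydroxy ynoate.

Step 20
Reactants: 26 tert-butyl (S)-4-hydroxyhex-2-ynoate, 27 hex-2-ynoic acid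
Product: 28 tert-butyl (S)-4-(hex-2-ynoyloxy)hex-2-ynoate
Conditions: DIC, DMAP (cat.), CH2Cl2, 0 °C
Reagents that add atoms: none
Why: Steglich esterification of the secondary propargylic alcohol with an alkynoic acid proceeds with retention at the stereocentre.

Step 21
Reactants: 28 tert-butyl diyne diester
Product: 29 (S)-4-(hex-2-ynoyloxy)hex-2-ynoic acid
Conditions: TFA, CH2Cl2, 0 °C → rt
Reagents that add atoms: none
Why: Acidolysis of the tert-butyl ester with loss of isobutene leaves the secondary propargylic ester intact.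

Step 22
Reactants: 21 acetonide 3α-ol, 29 (S)-4-(hex-2-ynoyloxy)hex-2-ynoic acid
Product: 30 3α-O-[(S)-4-(hex-2-ynoyloxy)hex-2-ynoyl] 8α,9α-acetonide
Conditions: DIC, DMAP (0.2 equiv), CH2Cl2, 0 °C → rt
Reagents that add atoms: none
Why: Steglich esterification of the equatorial C3 alcohol with the alkynoic acid avoids the Z-to-E isomerisation that an activated (Z)-enoic acid would risk.

Step 23
Reactants: 30 diyne ester acetonide
Product: 31 3α-O-[(S,2Z)-4-((Z)-hex-2-enoyloxy)hex-2-enoyl] 8α,9α-acetonide
Conditions: H2 (1 atm), Pd/CaCO3–Pb(OAc)2, quinoline, EtOAc, rt, stopped after 2 equiv H2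
Reagents that add atoms: none
Why: Lindlar semihydrogenation adds hydrogen syn to both conjugated alkynes to give the two (Z)-enoates, the 1,1-disubstituted isopropenyl alkene reacting much more slowly on the poisoned catalyst.

Step 24
Reactants: 31 (Z,Z)-ester acetonide
Product: 32 CNP0271544.1
Conditions: AcOH/THF/H2O (3:1:1), 45 °C
Reagents that add atoms: none
Why: Mild acid hydrolysis of the acetonide releases the cis 8α,9α-diol without affecting the esters, the (Z)-alkenes or the isopropenyl group.

**Compound list**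

1 | 2-methoxy-5-methylphenol | COc1ccc(C)cc1O | starting material
2 | 2-methoxy-5-methyl-1,4-benzoquinone | CC1=CC(=O)C(OC)=CC1=O | intermediate
3 | ethyl vinyl ketone | CCC(=O)C=C | starting material
4 | (Z)-3-(trimethylsilyloxy)penta-1,3-diene | C=C/C(O[Si](C)(C)C)=C/C | intermediate
5 | endo, cis-fused Diels–Alder adduct (4α-Me, 5β-Me, 10β-H; ring A silyl enol ether, ring B methoxy-enedione) | O=C1C=C(OC)C(=O)[C@H]2CC=C(O[Si](C)(C)C)[C@@H](C)[C@@]12C | intermediate
6 | cis-fused 3,6,9-trione (4α-Me, 5β-Me, 10β-H), not isolated | O=C1C=C(OC)C(=O)[C@H]2CCC(=O)[C@@H](C)[C@@]12C | intermediate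
7 | trans-fused 8-methoxy-4β,5β-dimethyl-10α-H-decal-7-ene-3,6,9-trione | O=C1[C@]2(C)[C@@H](C)C(=O)CC[C@H]2C(=O)C(OC)=C1 | intermediate
8 | 3β,9β-dihydroxy-8-methoxy-decal-7-en-6-one | O=C1[C@]2(C)[C@@H](C)[C@@H](O)CC[C@H]2[C@@H](O)C(OC)=C1 | intermediate
9 | 3β,9β-bis(TBS-oxy)-8-methoxy-decal-7-en-6-one | O=C1[C@]2(C)[C@@H](C)[C@@H](O[Si](C)(C)C(C)(C)C)CC[C@H]2[C@@H](O[Si](C)(C)C(C)(C)C)C(OC)=C1 | intermediate
10 | 6β-hydroxy-8-methoxy-7-ene (allylic alcohol, C6 configuration inconsequential), not isolated | O[C@H]1[C@]2(C)[C@@H](C)[C@@H](O[Si](C)(C)C(C)(C)C)CC[C@H]2[C@@H](O[Si](C)(C)C(C)(C)C)C(OC)=C1 | intermediate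
11 | 3β,9β-bis(TBS-oxy)-decal-6-en-8-one | O=C1C=C[C@]2(C)[C@@H](C)[C@@H](O[Si](C)(C)C(C)(C)C)CC[C@H]2[C@H]1O[Si](C)(C)C(C)(C)C | intermediate
12 | 3β,9α-bis(TBS-oxy)-decal-6-en-8-one | O=C1C=C[C@]2(C)[C@@H](C)[C@@H](O[Si](C)(C)C(C)(C)C)CC[C@H]2[C@@H]1O[Si](C)(C)C(C)(C)C | intermediate
13 | 7-iodo-3β,9α-bis(TBS-oxy)-decal-6-en-8-one | O=C1C(I)=C[C@]2(C)[C@@H](C)[C@@H](O[Si](C)(C)C(C)(C)C)CC[C@H]2[C@@H]1O[Si](C)(C)C(C)(C)C | intermediate
14 | isopropenylboronic acid pinacol ester | CC(=C)B1OC(C)(C)C(C)(C)O1 | starting material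
15 | 7-isopropenyl-3β,9α-bis(TBS-oxy)-decal-6-en-8-one | O=C1C(C(C)=C)=C[C@]2(C)[C@@H](C)[C@@H](O[Si](C)(C)C(C)(C)C)CC[C@H]2[C@@H]1O[Si](C)(C)C(C)(C)C | intermediate
16 | 7α-isopropenyl-3β,9α-bis(TBS-oxy)-decal-8-one | O=C1[C@H](C(C)=C)C[C@]2(C)[C@@H](C)[C@@H](O[Si](C)(C)C(C)(C)C)CC[C@H]2[C@@H]1O[Si](C)(C)C(C)(C)C | intermediate
17 | 8α-hydroxy-7α-isopropenyl-3β,9α-bis(TBS-oxy)-decalin | O[C@@H]1[C@H](C(C)=C)C[C@]2(C)[C@@H](C)[C@@H](O[Si](C)(C)C(C)(C)C)CC[C@H]2[C@@H]1O[Si](C)(C)C(C)(C)C | intermediate
18 | 7α-isopropenyl-4β,5β-dimethyl-10α-H-decalin-3β,8α,9α-triol | O[C@@H]1[C@H](C(C)=C)C[C@]2(C)[C@@H](C)[C@@H](O)CC[C@H]2[C@@H]1O | intermediate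
19 | 8α,9α-O-isopropylidene-3β-ol | CC1(C)O[C@@H]2[C@H](C(C)=C)C[C@]3(C)[C@@H](C)[C@@H](O)CC[C@H]3[C@@H]2O1 | intermediate
20 | 8α,9α-O-isopropylidene-3-ketone | CC1(C)O[C@@H]2[C@H](C(C)=C)C[C@]3(C)[C@@H](C)C(=O)CC[C@H]3[C@@H]2O1 | intermediate
21 | 8α,9α-O-isopropylidene-3α-ol | CC1(C)O[C@@H]2[C@H](C(C)=C)C[C@]3(C)[C@@H](C)[C@H](O)CC[C@H]3[C@@H]2O1 | intermediate
22 | (S)-pent-1-yn-3-ol | CC[C@H](O)C#C | starting material
23 | (S)-3-(tert-butyldimethylsilyloxy)pent-1-yne | CC[C@H](O[Si](C)(C)C(C)(C)C)C#C | intermediate
24 | lithium acetylide of 23, not isolated | CC[C@H](O[Si](C)(C)C(C)(C)C)C#C[Li] | intermediate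
25 | tert-butyl (S)-4-(tert-butyldimethylsilyloxy)hex-2-ynoate | CC[C@H](O[Si](C)(C)C(C)(C)C)C#CC(=O)OC(C)(C)C | intermediate
26 | tert-butyl (S)-4-hydroxyhex-2-ynoate | CC[C@H](O)C#CC(=O)OC(C)(C)C | intermediate
27 | hex-2-ynoic acid | CCCC#CC(=O)O | starting material
28 | tert-butyl (S)-4-(hex-2-ynoyloxy)hex-2-ynoate | CC[C@H](OC(=O)C#CCCC)C#CC(=O)OC(C)(C)C | intermediate
29 | (S)-4-(hex-2-ynoyloxy)hex-2-ynoic acid | CC[C@H](OC(=O)C#CCCC)C#CC(=O)O | intermediate
30 | 3α-O-[(S)-4-(hex-2-ynoyloxy)hex-2-ynoyl] 8α,9α-acetonide | CC1(C)O[C@@H]2[C@H](C(C)=C)C[C@]3(C)[C@@H](C)[C@H](OC(=O)C#C[C@H](CC)OC(=O)C#CCCC)CC[C@H]3[C@@H]2O1 | intermediate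
31 | 3α-O-[(S,2Z)-4-((Z)-hex-2-enoyloxy)hex-2-enoyl] 8α,9α-acetonide | CC1(C)O[C@@H]2[C@H](C(C)=C)C[C@]3(C)[C@@H](C)[C@H](OC(=O)/C=C\[C@H](CC)OC(=O)/C=C\CCC)CC[C@H]3[C@@H]2O1 | intermediate
32 | CNP0271544.1 | C=C(C)[C@@H]1C[C@]2(C)[C@@H](C)[C@H](OC(=O)/C=C\[C@H](CC)OC(=O)/C=C\CCC)CC[C@H]2[C@H](O)[C@@H]1O | target

**Step count**

Total: 24 steps. Longest linear sequence: 18 steps (steps 1, 3–16, 22–24) from 2-methoxy-5-methylphenol.

**Steps most likely to fail**

Step 3. The bulky titanium complex may turn over slowly at the methyl-substituted C5=C10 bond. Regiocontrol may be lost if the metal binds the C6 carbonyl in a monodentate way instead of chelating, and face selectivity at C5 may be insufficient. Fallback: starting again from 2 and 4, the cycloaddition is run with stoichiometric SnCl4 in CH2Cl2 at −78 °C, a chelating but achiral Lewis acid. This should give the racemate, that is 5 together with the enantiomeric adduct F1. The mixture is taken through the conditions of step 4 (the enantiomeric cis-fused trione F2 is not isolated) to racemic trione, that is 7 together with the enantiomeric trans-fused trione F3. The enantiomers are separated by preparative chromatography on a chiral stationary phase, and the route is rejoined at 7.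

Step 11. Hydride delivery to C6, next to quaternary C5, may be slow. The dienolate may be protonated at the terminal carbon and give the conjugated isopropylidene ketone, or protonation at C7 may occur from the wrong face. Fallback: setting out from 12, the enone is hydrogenated (H2, Pd/C, EtOAc) to the saturated 8-ketone F4. Deprotonation with LDA in THF at −78 °C on the CH2 side, away from the silyloxy-bearing C9, gives the lithium enolate F5. This is trapped with acetone in the presence of ZnCl2 as the 7-(2-hydroxypropan-2-yl) ketone F6. Acid-catalysed dehydration (TsOH, toluene, 60 °C) gives the conjugated 7-isopropylidene ketone F7. This is deconjugated in the classical way: KOt-Bu in THF/t-BuOH forms the extended potassium dienolate F8, and a cold AcOH quench protonates it kinetically at C7 to give 16, where the route is rejoined.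

Step 23. On the most advanced intermediate, the electron-poor alkynes may be over-reduced to saturated esters, the isopropenyl group may be partly hydrogenated, or the catalyst may isomerise the (Z)-enoates. Fallback: setting out from 28, the semihydrogenation is done on the small fragment under the same catalyst to give the tert-butyl (Z,Z)-diester F9. TFA then gives the (Z,Z)-acid F10. This is converted under neutral conditions with 1-chloro-N,N,2-trimethylpropenylamine into the (Z,Z)-acid chloride F11. Reaction of F11 with alcohol 21 and pyridine in CH2Cl2 at −20 °C, without DMAP, gives 31, where the route is rejoined.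

**Further compounds**

F1 | step 3 | enantiomer of adduct 5 | O=C1C=C(OC)C(=O)[C@@H]2CC=C(O[Si](C)(C)C)[C@H](C)[C@]12C
F2 | step 3 | enantiomer of cis-fused trione 6 | O=C1C=C(OC)C(=O)[C@@H]2CCC(=O)[C@H](C)[C@]12C
F3 | step 3 | enantiomer of trans-fused trione 7 | O=C1[C@@]2(C)[C@H](C)C(=O)CC[C@@H]2C(=O)C(OC)=C1
F4 | step 11 | 3β,9α-bis(TBS-oxy)-4β,5β-dimethyl-10α-H-decal-8-one | O=C1CC[C@]2(C)[C@@H](C)[C@@H](O[Si](C)(C)C(C)(C)C)CC[C@H]2[C@@H]1O[Si](C)(C)C(C)(C)C
F5 | step 11 | lithium 7-en-8-olate of F4 | [Li]OC1=CC[C@]2(C)[C@@H](C)[C@@H](O[Si](C)(C)C(C)(C)C)CC[C@H]2[C@@H]1O[Si](C)(C)C(C)(C)C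
F6 | step 11 | 7α-(2-hydroxypropan-2-yl)-3β,9α-bis(TBS-oxy)-decal-8-one | O=C1[C@H](C(C)(C)O)C[C@]2(C)[C@@H](C)[C@@H](O[Si](C)(C)C(C)(C)C)CC[C@H]2[C@@H]1O[Si](C)(C)C(C)(C)C
F7 | step 11 | 7-isopropylidene-3β,9α-bis(TBS-oxy)-decal-8-one | O=C1C(=C(C)C)C[C@]2(C)[C@@H](C)[C@@H](O[Si](C)(C)C(C)(C)C)CC[C@H]2[C@@H]1O[Si](C)(C)C(C)(C)C
F8 | step 11 | potassium dienolate of F7 | [K+].[O-]C1=C(C(C)=C)C[C@]2(C)[C@@H](C)[C@@H](O[Si](C)(C)C(C)(C)C)CC[C@H]2[C@@H]1O[Si](C)(C)C(C)(C)C
F9 | step 23 | tert-butyl (S,2Z)-4-((Z)-hex-2-enoyloxy)hex-2-enoate | CC[C@H](OC(=O)/C=C\CCC)/C=C\C(=O)OC(C)(C)C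
F10 | step 23 | (S,2Z)-4-((Z)-hex-2-enoyloxy)hex-2-enoic acid | CC[C@H](OC(=O)/C=C\CCC)/C=C\C(=O)O
F11 | step 23 | (S,2Z)-4-((Z)-hex-2-enoyloxy)hex-2-enoyl chloride | CC[C@H](OC(=O)/C=C\CCC)/C=C\C(=O)Cl
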